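## Analysis of the target

The target is a flavan-3-ol: a benzopyran (aromatic ring A fused to the dihydropyran ring C) carrying aryl ring B at C2, with galloyl esters on O7 (ring A) and O3' (ring B). There are only two stereocentres, C2 (R) and C3 (S). They are adjacent in ring C, with ring B and the 3-OH trans, which is the (+)-catechin series; I checked the SMILES and it reads (2R,3S). Of the five oxygens on the core, two (O7, O3') are acylated and three (O5, O4', O3-H) are free, so the synthesis must tell O7 from O5 and O3' from O4'. Acylating commercial (+)-catechin cannot do this.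

The sensitive groups are:
- the aryl gallates, which are cleaved by base and nucleophiles, and the 3'-ester can migrate to a free O4';
- the electron-rich rings;
- the C2–O1 benzylic ether para to O4', which is open to ionisation, to quinone-methide epimerisation under base, and to hydrogenolysis.

Two features of this structure invite the route:
- In ring A, C4a is flanked by O1 and O5 and is para to O7. A 2,4,6-trioxygenated benzaldehyde (formyl carbon = C4) therefore singles out O7, while the two ortho oxygens stay equivalent until one is benzylated.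
- C2 (O1, ring B, H) and C3 (OH, H) carry exactly the pattern that hydroboration–oxidation writes onto the C2=C3 enol ether of a flav-2-ene: boron beta to O1, H and O delivered syn, hence trans.

Both stereocentres can therefore be postponed until the whole skeleton exists as a flat, achiral chromene.

## Retrosynthetic reasoning

**18 ⇒ 17.** The last step is a neutral hydrogenolysis. All oxygens that must end free (O5, O4' and the six galloyl oxygens) are benzyl ethers in 17; O3-H is left free. Nothing basic touches the two aryl esters once they exist.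

**17 ⇒ 14 + 15 (through 16).** The two ester C–O bonds at O7 and O3' are cut. Triol 14 has exactly these two phenols free and one hindered secondary alcohol. The forward reaction is a phenol-selective acylation with acid chloride 16, made in the flask from commercial acid 15.

**14 ⇒ 13.** The two free phenols of 14 are silyl ethers in 13. This is the protecting-group code of the route: silyl marks the oxygens that will be galloylated, benzyl marks those that end free. Cleaving the silyl ethers with fluoride leaves benzyl ethers and both stereocentres alone.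

**13 ⇒ 11 (key disconnection).** The C2–H and C3–O bonds are cut and both stereocentres are removed together, leaving the achiral 2-aryl-4H-chromene (flav-2-ene) 11. This cut is chosen because no substitution at the ionisable C2 and no enolisable carbonyl is then needed at any stage. The forward reaction must add H to C2 and O to C3 on one face (through borane 12), with the face chosen by a chiral monoalkylborane.

**11 ⇒ 4 + 8 (through 9 and 10).** Ring C is cut at O1–C2 and C3–C4, a retro-hetero-Diels–Alder. The fragments are o-quinone methide 9, released from salicyl alcohol 4, and enol silane 8. The two ring halves join in one operation with unambiguous regiochemistry; cycloadduct 10 loses silanol to give 11.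

**4 ⇒ 3 ⇒ 2 ⇒ 1.** Ring A comes from aldehyde 1. Its para OH (the future O7) is the most acidic and least hindered and is silylated first (2). One of the two equivalent ortho OH groups is then benzylated (3, future O5). The remaining one is the future O1. The formyl carbon is reduced to the future C4 (4).

**8 ⇒ 7 ⇒ 6 ⇒ 5.** Ring B with C2 comes from acetophenone 5. The OH para to the acetyl group (future O4') is benzylated selectively (6), the meta OH (future O3') is silylated (7), and the methyl ketone is turned into enol silane 8.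

## Alternatives that were turned down

**Alternative 1:** the textbook route. Disconnection at O1–C2 of an open-chain diol. Forward: Sharpless asymmetric dihydroxylation [K2OsO2(OH)4, (DHQ)2PHAL, K3Fe(CN)6] of the (E)-1,3-diarylpropene A1 gives the syn-diol A2, which is closed by substitution at C2 with inversion (cyclic orthoester or Mitsunobu).
- The ring closure is a substitution at a benzylic carbon para to an alkoxy group, where SN1 leakage erodes the trans/cis ratio.
- A1 needs a hydroxide-mediated Claisen–Schmidt condensation, which does not tolerate the aryl silyl code, plus a carbonyl deoxygenation.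
- From the two ring fragments it takes about five steps to do what steps 7 and 8 do in two.

**Alternative 2:** disconnection at C2–C1'. Forward: asymmetric conjugate addition of a ring B arylboron reagent to chromone A3 ([Rh(C2H4)2Cl]2 with a chiral diene) gives the (2S)-flavanone A4.
- The C4 carbonyl distinguishes O5 from O7 for free, but the key step sets only C2.
- The 3-OH must then go in through the enolate of A4, which opens by retro-oxa-Michael reaction and racemises C2.
- The C4 carbonyl must finally be removed in two more reductions. The oxidation level is wrong at two carbons.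

**Alternative 3:** disconnection at O1–C2 and C3=C4. Forward: iridium-catalysed asymmetric allylic etherification ([Ir(cod)Cl]2, phosphoramidite) gives the branched aryl allyl ether A5; ring-closing metathesis (second-generation Grubbs catalyst) gives the (2S)-flav-3-ene A6; substrate-controlled hydroboration follows.
- The allyl ether in A5 is doubly activated (allylic, and benzylic to a p-alkoxyaryl group). It can re-ionise under the catalyst, eroding ee and giving the linear isomer.
- Hydroboration of the styrenic C3=C4 bond of A6 does not reliably distinguish C3 from C4.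
- Two precious-metal steps and three operations replace steps 7 and 8.

Key step: step 8

Remark: acylating commercial (+)-catechin is taken to be a partial synthesis; the route builds the flavan from achiral benzenoid starting materials.

Abbreviations: Bn = benzyl, TIPS = triisopropylsilyl, TMS = trimethylsilyl, Ipc = isopinocampheyl.

## Route

Step 1
Reactants: 1 2,4,6-trihydroxybenzaldehyde
Product: 2 2,6-dihydroxy-4-[(triisopropylsilyl)oxy]benzaldehyde
Conditions: TIPSCl (1.05 equiv), imidazole, DMF, 0 °C
Reagents that add atoms: triisopropylsilyl chloride, CC(C)[Si](Cl)(C(C)C)C(C)C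
Why: Regioselective O-silylation; the 4-OH is the most acidic hydroxyl and the only one neither hydrogen-bonded to nor flanking the formyl group, so the bulky silyl chloride should take it alone.

Step 2
Reactants: 2 2,6-dihydroxy-4-[(triisopropylsilyl)oxy]benzaldehyde
Product: 3 2-(benzyloxy)-6-hydroxy-4-[(triisopropylsilyl)oxy]benzaldehyde
Conditions: BnOH (1.05 equiv), PPh3, DIAD, THF, 0 °C to rt
Reagents that add atoms: benzyl alcohol, OCc1ccccc1
Why: Mitsunobu etherification under neutral conditions that spare the aryl silyl ether; the two ortho OH groups are equivalent, and after the first benzylation the remaining OH is locked in the hydrogen bond to C=O and should not react further.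

Step 3
Reactants: 3 2-(benzyloxy)-6-hydroxy-4-[(triisopropylsilyl)oxy]benzaldehyde
Product: 4 3-(benzyloxy)-2-(hydroxymethyl)-5-[(triisopropylsilyl)oxy]phenol
Conditions: NaBH4, THF/MeOH, −10 to 0 °C; pH 7 phosphate buffer; used crude
Reagents that add atoms: none
Why: Hydride reduction of the aldehyde to the salicyl alcohol; low temperature, short time and a neutral quench are meant to stop at the alcohol and keep the acid-labile product intact.

Step 4
Reactants: 5 1-(3,4-dihydroxyphenyl)ethan-1-one
Product: 6 1-[4-(benzyloxy)-3-hydroxyphenyl]ethan-1-one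
Conditions: BnCl (1.0 equiv), NaHCO3, NaI (cat.), DMF, 40 °C
Reagents that add atoms: benzyl chloride, ClCc1ccccc1
Why: Williamson etherification with a weak base; only the 4-OH, whose phenoxide is conjugated with the acetyl group, is deprotonated appreciably, so mono-benzylation at the future O4' is expected.

Step 5
Reactants: 6 1-[4-(benzyloxy)-3-hydroxyphenyl]ethan-1-one
Product: 7 1-{4-(benzyloxy)-3-[(triisopropylsilyl)oxy]phenyl}ethan-1-one
Conditions: TIPSCl, imidazole, DMF, rt
Reagents that add atoms: triisopropylsilyl chloride, CC(C)[Si](Cl)(C(C)C)C(C)C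
Why: Standard silylation of the one remaining phenol; it marks O3' as a future acylation site.

Step 6
Reactants: 7 1-{4-(benzyloxy)-3-[(triisopropylsilyl)oxy]phenyl}ethan-1-one
Product: 8 ({1-[4-(benzyloxy)-3-[(triisopropylsilyl)oxy]phenyl]ethenyl}oxy)trimethylsilane
Conditions: TMSOTf, Et3N, CH2Cl2, 0 °C; used crude
Reagents that add atoms: trimethylsilyl trifluoromethanesulfonate, C[Si](C)(C)OS(=O)(=O)C(F)(F)F
Why: Soft enolisation of a methyl aryl ketone, which has only one enolisable position, to the trimethylsilyl enol ether; aryl silyl and benzyl ethers are inert.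

Step 7
Reactants: 4 3-(benzyloxy)-2-(hydroxymethyl)-5-[(triisopropylsilyl)oxy]phenol; 8 ({1-[4-(benzyloxy)-3-[(triisopropylsilyl)oxy]phenyl]ethenyl}oxy)trimethylsilane
Product: 11 5-(benzyloxy)-2-{4-(benzyloxy)-3-[(triisopropylsilyl)oxy]phenyl}-7-[(triisopropylsilyl)oxy]-4H-chromene, via o-quinone methide 9 (not isolated), via 2-silyloxychroman cycloadduct 10 (not isolated)
Conditions: 8 (3 equiv), 4 Å MS, toluene, 100 °C, slow addition of 4; then PPTS (5 mol %), 60 °C; Et3N quench
Reagents that add atoms: none
Why: Thermal dehydration of 4 gives o-quinone methide 9 from the only free phenol, and an inverse-demand hetero-Diels–Alder reaction with 8 joins the nucleophilic CH2 terminus to the methide carbon (C3–C4) and the phenoxide oxygen to the oxocarbenium carbon (O1–C2) to give 10. Acid-catalysed loss of trimethylsilanol from the mixed ketal 10 gives the aryl-conjugated enol ether 11; the excess of 8 and slow addition should outrun self-condensation of 9.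

Step 8
Reactants: 11 5-(benzyloxy)-2-{4-(benzyloxy)-3-[(triisopropylsilyl)oxy]phenyl}-7-[(triisopropylsilyl)oxy]-4H-chromene
Product: 13 (2R,3S)-5-(benzyloxy)-2-{4-(benzyloxy)-3-[(triisopropylsilyl)oxy]phenyl}-7-[(triisopropylsilyl)oxy]-3,4-dihydro-2H-chromen-3-ol, via isopinocampheyl(flavan-3-yl)borane 12 (not isolated)
Conditions: (IpcBH2)2·TMEDA [from (+)-α-pinene], BF3·OEt2, THF, rt, filter; 11, −25 °C; then NaBO3·4H2O, THF/H2O, rt
Reagents that add atoms: sodium perborate tetrahydrate, [Na+].[Na+].O[B-]1(O)OO[B-](O)(O)OO1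
Why: Asymmetric hydroboration–oxidation: the B–H bond of IpcBH2 adds across C2=C3 of 11 through a concerted four-centre syn transition state, and perborate oxidises the C3–B bond of 12 with retention. The closest known reactions are the IpcBH2 hydroboration of 1-arylcycloalkenes to trans-2-arylcycloalkanols and the borane hydroboration of flav-2-enes to 2,3-trans-flavan-3-ols. No ring is closed; ring C is already in place and only goes from a planar enol ether to the half-chair of the flavan. Regiochemistry (boron to C3, hydrogen to C2) is secured twice by the substrate, because C3 is both beta to O1 of the enol ether and remote from the 2-aryl group. The relative configuration follows from the mechanism: H at C2 and B (then OH) at C3 enter on the same face, so ring B and the 3-OH end up trans. The absolute configuration is set by the reagent: the isopinocampheyl group from (+)-α-pinene should deliver boron to the C3 face that leads to (2R,3S), by analogy with the sense known for 1-arylcycloalkenes, and the antipodal reagent is equally accessible should the ring oxygen reverse the preference. Chemoselectivity needs no help, since 11 has no other alkene, carbonyl or acidic hydrogen and benzyl and aryl silyl ethers are inert to the borane and to perborate.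

Step 9
Reactants: 13 (2R,3S)-5-(benzyloxy)-2-{4-(benzyloxy)-3-[(triisopropylsilyl)oxy]phenyl}-7-[(triisopropylsilyl)oxy]-3,4-dihydro-2H-chromen-3-ol
Product: 14 (2R,3S)-5-(benzyloxy)-2-[4-(benzyloxy)-3-hydroxyphenyl]-3,4-dihydro-2H-chromene-3,7-diol
Conditions: Bu4NF (2.4 equiv), AcOH (2.4 equiv), THF, 0 °C
Reagents that add atoms: none
Why: Fluoride cleavage of the two aryl Si–O bonds, buffered so that the phenols are not left as free phenoxides; O4' is benzylated, so the quinone-methide pathway that epimerises C2 in free catechins is closed.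

Step 10
Reactants: 14 (2R,3S)-5-(benzyloxy)-2-[4-(benzyloxy)-3-hydroxyphenyl]-3,4-dihydro-2H-chromene-3,7-diol; 15 3,4,5-tris(benzyloxy)benzoic acid
Product: 17 (2R,3S)-5-(benzyloxy)-2-{4-(benzyloxy)-3-[3,4,5-tris(benzyloxy)benzoyloxy]phenyl}-3-hydroxy-3,4-dihydro-2H-chromen-7-yl 3,4,5-tris(benzyloxy)benzoate, via 3,4,5-tris(benzyloxy)benzoyl chloride 16 (not isolated)
Conditions: 15 (2.2 equiv), (COCl)2, DMF (cat.), CH2Cl2, rt, evaporate; then 14, Et3N, CH2Cl2, −20 to 0 °C, no DMAP
Reagents that add atoms: none
Why: Acid chloride formation followed by phenol-selective acylation; with an amine base and no acyl-transfer catalyst the two phenols should react far faster than the hindered secondary 3-OH.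

Step 11
Reactants: 17 (2R,3S)-5-(benzyloxy)-2-{4-(benzyloxy)-3-[3,4,5-tris(benzyloxy)benzoyloxy]phenyl}-3-hydroxy-3,4-dihydro-2H-chromen-7-yl 3,4,5-tris(benzyloxy)benzoate
Product: 18 (2R,3S)-3,5-dihydroxy-2-[4-hydroxy-3-(3,4,5-trihydroxybenzoyloxy)phenyl]-3,4-dihydro-2H-chromen-7-yl 3,4,5-trihydroxybenzoate [(+)-catechin 7,3'-di-O-gallate]
Conditions: H2 (1 atm), Pd(OH)2/C, THF/EtOAc, rt
Reagents that add atoms: none
Why: Hydrogenolysis of all eight benzyl ethers in a neutral, non-nucleophilic medium, which leaves the two aryl esters and both stereocentres untouched; the reaction should be stopped as soon as debenzylation is complete.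

## Compound list

1 | 2,4,6-trihydroxybenzaldehyde | O=Cc1c(O)cc(O)cc1O | starting material
2 | 2,6-dihydroxy-4-[(triisopropylsilyl)oxy]benzaldehyde | O=Cc1c(O)cc(O[Si](C(C)C)(C(C)C)C(C)C)cc1O | intermediate
3 | 2-(benzyloxy)-6-hydroxy-4-[(triisopropylsilyl)oxy]benzaldehyde | O=Cc1c(O)cc(O[Si](C(C)C)(C(C)C)C(C)C)cc1OCc1ccccc1 | intermediate
4 | 3-(benzyloxy)-2-(hydroxymethyl)-5-[(triisopropylsilyl)oxy]phenol | OCc1c(O)cc(O[Si](C(C)C)(C(C)C)C(C)C)cc1OCc1ccccc1 | intermediate
5 | 1-(3,4-dihydroxyphenyl)ethan-1-one | CC(=O)c1ccc(O)c(O)c1 | starting material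
6 | 1-[4-(benzyloxy)-3-hydroxyphenyl]ethan-1-one | CC(=O)c1ccc(OCc2ccccc2)c(O)c1 | intermediate
7 | 1-{4-(benzyloxy)-3-[(triisopropylsilyl)oxy]phenyl}ethan-1-one | CC(=O)c1ccc(OCc2ccccc2)c(O[Si](C(C)C)(C(C)C)C(C)C)c1 | intermediate
8 | ({1-[4-(benzyloxy)-3-[(triisopropylsilyl)oxy]phenyl]ethenyl}oxy)trimethylsilane | C=C(O[Si](C)(C)C)c1ccc(OCc2ccccc2)c(O[Si](C(C)C)(C(C)C)C(C)C)c1 | intermediate
9 | 5-(benzyloxy)-6-methylidene-3-[(triisopropylsilyl)oxy]cyclohexa-2,4-dien-1-one (o-quinone methide) | C=C1C(=O)C=C(O[Si](C(C)C)(C(C)C)C(C)C)C=C1OCc1ccccc1 | intermediate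
10 | 5-(benzyloxy)-2-{4-(benzyloxy)-3-[(triisopropylsilyl)oxy]phenyl}-7-[(triisopropylsilyl)oxy]-2-[(trimethylsilyl)oxy]chromane (racemic at C2) | C[Si](C)(C)OC1(CCc2c(OCc3ccccc3)cc(O[Si](C(C)C)(C(C)C)C(C)C)cc2O1)c1ccc(OCc2ccccc2)c(O[Si](C(C)C)(C(C)C)C(C)C)c1 | intermediate
11 | 5-(benzyloxy)-2-{4-(benzyloxy)-3-[(triisopropylsilyl)oxy]phenyl}-7-[(triisopropylsilyl)oxy]-4H-chromene | CC(C)[Si](Oc1cc(OCc2ccccc2)c2CC=C(c3ccc(OCc4ccccc4)c(O[Si](C(C)C)(C(C)C)C(C)C)c3)Oc2c1)(C(C)C)C(C)C | intermediate
12 | isopinocampheyl[2,3-trans-5-(benzyloxy)-2-{4-(benzyloxy)-3-[(triisopropylsilyl)oxy]phenyl}-7-[(triisopropylsilyl)oxy]chroman-3-yl]borane (Ipc from (+)-α-pinene; flavan part configured as in 13) | C[C@H]1[C@H]([BH][C@H]3Cc4c(OCc5ccccc5)cc(O[Si](C(C)C)(C(C)C)C(C)C)cc4O[C@@H]3c3ccc(OCc4ccccc4)c(O[Si](C(C)C)(C(C)C)C(C)C)c3)C[C@@H]2C[C@H]1C2(C)C | intermediate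
13 | (2R,3S)-5-(benzyloxy)-2-{4-(benzyloxy)-3-[(triisopropylsilyl)oxy]phenyl}-7-[(triisopropylsilyl)oxy]-3,4-dihydro-2H-chromen-3-ol | CC(C)[Si](Oc1cc(OCc2ccccc2)c2c(c1)O[C@H](c1ccc(OCc3ccccc3)c(O[Si](C(C)C)(C(C)C)C(C)C)c1)[C@@H](O)C2)(C(C)C)C(C)C | intermediate
14 | (2R,3S)-5-(benzyloxy)-2-[4-(benzyloxy)-3-hydroxyphenyl]-3,4-dihydro-2H-chromene-3,7-diol | Oc1cc(OCc2ccccc2)c2c(c1)O[C@H](c1ccc(OCc3ccccc3)c(O)c1)[C@@H](O)C2 | intermediate
15 | 3,4,5-tris(benzyloxy)benzoic acid | OC(=O)c1cc(OCc2ccccc2)c(OCc2ccccc2)c(OCc2ccccc2)c1 | starting material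
16 | 3,4,5-tris(benzyloxy)benzoyl chloride | ClC(=O)c1cc(OCc2ccccc2)c(OCc2ccccc2)c(OCc2ccccc2)c1 | intermediate
17 | (2R,3S)-5-(benzyloxy)-2-{4-(benzyloxy)-3-[3,4,5-tris(benzyloxy)benzoyloxy]phenyl}-3-hydroxy-3,4-dihydro-2H-chromen-7-yl 3,4,5-tris(benzyloxy)benzoate | O=C(Oc1cc(OCc2ccccc2)c2c(c1)O[C@H](c1ccc(OCc3ccccc3)c(OC(=O)c3cc(OCc4ccccc4)c(OCc4ccccc4)c(OCc4ccccc4)c3)c1)[C@@H](O)C2)c1cc(OCc2ccccc2)c(OCc2ccccc2)c(OCc2ccccc2)c1 | intermediate
18 | (+)-catechin 7,3'-di-O-gallate, (2R,3S)-3,5-dihydroxy-2-[4-hydroxy-3-(3,4,5-trihydroxybenzoyloxy)phenyl]-3,4-dihydro-2H-chromen-7-yl 3,4,5-trihydroxybenzoate | O=C(Oc1cc(O)c2c(c1)O[C@H](c1ccc(O)c(OC(=O)c3cc(O)c(O)c(O)c3)c1)[C@@H](O)C2)c1cc(O)c(O)c(O)c1 | target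

## Step count and least certain steps

Total step count: 11. Longest linear sequence: 8 steps (steps 1, 2, 3, 7, 8, 9, 10, 11); steps 4 to 6 form the second branch.

**Step 8 (key step).** The likeliest failure is insufficient facial discrimination, because the reagent-control model comes from carbocyclic 1-arylcycloalkenes and the ring oxygen may weaken or reverse it. Two further dangers are slow addition to the hindered trisubstituted alkene and beta-elimination of the beta-aryloxy alkylborane with opening of ring C. Fallback, from 11 back to 13: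
- Hydroboration of 11 with BH3·SMe2 and perborate oxidation gives the racemic 2,3-trans-flavan-3-ol F1; the relative configuration is still fixed by syn addition.
- Esterification with (S)-O-methylmandelic acid (DCC, DMAP cat.) gives the (2R,3S)-flavanyl (S)-O-methylmandelate F2 and its (2S,3R) diastereomer F3, which are separated by chromatography or crystallisation.
- Reductive cleavage of F2 with i-Bu2AlH (CH2Cl2, −78 °C) returns the route to 13.

**Step 7.** The likeliest failure is self-condensation of the o-quinone methide with the electron-rich ring of a second molecule of 4. Others are loss of enol silane 8 to the water released, and acid-induced disproportionation of the chromene during elimination. Fallback, from 3 and 7 back to 11, making the C3–C4 bond by carbonyl chemistry instead: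
- Aldol addition of the lithium enolate of 7 (LiN(SiMe3)2, THF, −78 °C) to 3, whose phenol is transiently silylated (TMSCl, Et3N), and dehydration on dilute-acid work-up give the (E)-2-hydroxychalcone-type enone F4.
- Conjugate reduction ([(PPh3)CuH]6 cat., PhSiH3, toluene) gives the saturated hydroxy ketone F5.
- Cyclodehydration (PPTS, toluene, water separator) gives 11.

**Step 3.** The likeliest failure is over-reduction to the o-cresol through hydride capture of an o-quinone methide, or oligomerisation of the very electron-rich salicyl alcohol during isolation. Fallback, from 3 back to 11: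
- Reductive amination of 3 with morpholine and NaBH(OAc)3 (1,2-dichloroethane) gives the stable Mannich base F6.
- Heating F6 with 8 (toluene or xylene, 110 to 130 °C) releases morpholine and the same o-quinone methide 9, and the sequence of step 7 returns the route to 11.

**Step 10.** The likeliest failure is over-acylation at the secondary 3-OH, or incomplete acylation at the 3'-OH flanked by the 4'-benzyloxy group when the conditions are kept mild enough to spare O3. Fallback, from 13 back to 18:
- Acylation of the 3-OH of 13 (CbzCl, pyridine, DMAP) gives the 3-O-benzyl carbonate F7.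
- Buffered Bu4NF/AcOH gives the diphenol F8.
- Exhaustive acylation with 16 (Et3N, DMAP cat.) gives the bis-gallate carbonate F9.
- Hydrogenolysis under the conditions of step 11 removes the carbonate with the benzyl ethers and gives 18.

**Step 11.** The likeliest failures are hydrogenolytic scission of the benzylic C2–O1 bond during the long exposure needed for eight benzyl ethers, a 3'-to-4' acyl shift once O4' is bare, and stalling by catalyst poisoning. Fallback, from 17 back to 18: non-reductive debenzylation with BCl3 and pentamethylbenzene as cation trap (CH2Cl2, −78 °C; quench with MeOH/CHCl3 at low temperature). This cleaves aryl benzyl ethers heterolytically and leaves aryl esters and the ring C ether intact. It makes no new intermediate.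

## Further compounds

F1 | step 8 | racemic 2,3-trans-5-(benzyloxy)-2-{4-(benzyloxy)-3-[(triisopropylsilyl)oxy]phenyl}-7-[(triisopropylsilyl)oxy]-3,4-dihydro-2H-chromen-3-ol (1:1 mixture of 2R,3S and 2S,3R) | CC(C)[Si](Oc1cc(OCc2ccccc2)c2c(c1)O[C@H](c1ccc(OCc3ccccc3)c(O[Si](C(C)C)(C(C)C)C(C)C)c1)[C@@H](O)C2)(C(C)C)C(C)C.CC(C)[Si](Oc1cc(OCc2ccccc2)c2c(c1)O[C@@H](c1ccc(OCc3ccccc3)c(O[Si](C(C)C)(C(C)C)C(C)C)c1)[C@H](O)C2)(C(C)C)C(C)C
F2 | step 8 | (2R,3S)-5-(benzyloxy)-2-{4-(benzyloxy)-3-[(triisopropylsilyl)oxy]phenyl}-7-[(triisopropylsilyl)oxy]-3,4-dihydro-2H-chromen-3-yl (2S)-2-methoxy-2-phenylacetate | CO[C@H](C(=O)O[C@H]1Cc2c(OCc3ccccc3)cc(O[Si](C(C)C)(C(C)C)C(C)C)cc2O[C@@H]1c1ccc(OCc2ccccc2)c(O[Si](C(C)C)(C(C)C)C(C)C)c1)c1ccccc1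
F3 | step 8 | (2S,3R)-5-(benzyloxy)-2-{4-(benzyloxy)-3-[(triisopropylsilyl)oxy]phenyl}-7-[(triisopropylsilyl)oxy]-3,4-dihydro-2H-chromen-3-yl (2S)-2-methoxy-2-phenylacetate | CO[C@H](C(=O)O[C@@H]1Cc2c(OCc3ccccc3)cc(O[Si](C(C)C)(C(C)C)C(C)C)cc2O[C@H]1c1ccc(OCc2ccccc2)c(O[Si](C(C)C)(C(C)C)C(C)C)c1)c1ccccc1
F4 | step 7 | (E)-3-{2-(benzyloxy)-6-hydroxy-4-[(triisopropylsilyl)oxy]phenyl}-1-{4-(benzyloxy)-3-[(triisopropylsilyl)oxy]phenyl}prop-2-en-1-one | O=C(/C=C/c1c(O)cc(O[Si](C(C)C)(C(C)C)C(C)C)cc1OCc1ccccc1)c1ccc(OCc2ccccc2)c(O[Si](C(C)C)(C(C)C)C(C)C)c1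
F5 | step 7 | 3-{2-(benzyloxy)-6-hydroxy-4-[(triisopropylsilyl)oxy]phenyl}-1-{4-(benzyloxy)-3-[(triisopropylsilyl)oxy]phenyl}propan-1-one | O=C(CCc1c(O)cc(O[Si](C(C)C)(C(C)C)C(C)C)cc1OCc1ccccc1)c1ccc(OCc2ccccc2)c(O[Si](C(C)C)(C(C)C)C(C)C)c1
F6 | step 3 | 3-(benzyloxy)-2-(morpholin-4-ylmethyl)-5-[(triisopropylsilyl)oxy]phenol | Oc1cc(O[Si](C(C)C)(C(C)C)C(C)C)cc(OCc2ccccc2)c1CN1CCOCC1
F7 | step 10 | benzyl (2R,3S)-5-(benzyloxy)-2-{4-(benzyloxy)-3-[(triisopropylsilyl)oxy]phenyl}-7-[(triisopropylsilyl)oxy]-3,4-dihydro-2H-chromen-3-yl carbonate | CC(C)[Si](Oc1cc(OCc2ccccc2)c2c(c1)O[C@H](c1ccc(OCc3ccccc3)c(O[Si](C(C)C)(C(C)C)C(C)C)c1)[C@@H](OC(=O)OCc1ccccc1)C2)(C(C)C)C(C)C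
F8 | step 10 | benzyl (2R,3S)-5-(benzyloxy)-2-[4-(benzyloxy)-3-hydroxyphenyl]-7-hydroxy-3,4-dihydro-2H-chromen-3-yl carbonate | Oc1cc(OCc2ccccc2)c2c(c1)O[C@H](c1ccc(OCc3ccccc3)c(O)c1)[C@@H](OC(=O)OCc1ccccc1)C2
F9 | step 10 | (2R,3S)-5-(benzyloxy)-3-[(benzyloxycarbonyl)oxy]-2-{4-(benzyloxy)-3-[3,4,5-tris(benzyloxy)benzoyloxy]phenyl}-3,4-dihydro-2H-chromen-7-yl 3,4,5-tris(benzyloxy)benzoate | O=C(Oc1cc(OCc2ccccc2)c2c(c1)O[C@H](c1ccc(OCc3ccccc3)c(OC(=O)c3cc(OCc4ccccc4)c(OCc4ccccc4)c(OCc4ccccc4)c3)c1)[C@@H](OC(=O)OCc1ccccc1)C2)c1cc(OCc2ccccc2)c(OCc2ccccc2)c(OCc2ccccc2)c1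
F0 | step 11 | none | none
A1 | alternative 1 | 3-(benzyloxy)-2-[(2E)-3-{4-(benzyloxy)-3-[(triisopropylsilyl)oxy]phenyl}prop-2-en-1-yl]-5-[(triisopropylsilyl)oxy]phenol | Oc1cc(O[Si](C(C)C)(C(C)C)C(C)C)cc(OCc2ccccc2)c1C/C=C/c1ccc(OCc2ccccc2)c(O[Si](C(C)C)(C(C)C)C(C)C)c1
A2 | alternative 1 | (1S,2S)-3-{2-(benzyloxy)-6-hydroxy-4-[(triisopropylsilyl)oxy]phenyl}-1-{4-(benzyloxy)-3-[(triisopropylsilyl)oxy]phenyl}propane-1,2-diol | Oc1cc(O[Si](C(C)C)(C(C)C)C(C)C)cc(OCc2ccccc2)c1C[C@H](O)[C@@H](O)c1ccc(OCc2ccccc2)c(O[Si](C(C)C)(C(C)C)C(C)C)c1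
A3 | alternative 2 | 5-(benzyloxy)-7-[(triisopropylsilyl)oxy]-4H-chromen-4-one | O=c1ccoc2cc(O[Si](C(C)C)(C(C)C)C(C)C)cc(OCc3ccccc3)c12
A4 | alternative 2 | (2S)-5-(benzyloxy)-2-{4-(benzyloxy)-3-[(triisopropylsilyl)oxy]phenyl}-7-[(triisopropylsilyl)oxy]-2,3-dihydro-4H-chromen-4-one | O=C1C[C@@H](c2ccc(OCc3ccccc3)c(O[Si](C(C)C)(C(C)C)C(C)C)c2)Oc2cc(O[Si](C(C)C)(C(C)C)C(C)C)cc(OCc3ccccc3)c12
A5 | alternative 3 | 1-(benzyloxy)-3-{[(1S)-1-{4-(benzyloxy)-3-[(triisopropylsilyl)oxy]phenyl}prop-2-en-1-yl]oxy}-2-ethenyl-5-[(triisopropylsilyl)oxy]benzene | C=Cc1c(OCc2ccccc2)cc(O[Si](C(C)C)(C(C)C)C(C)C)cc1O[C@@H](C=C)c1ccc(OCc2ccccc2)c(O[Si](C(C)C)(C(C)C)C(C)C)c1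
A6 | alternative 3 | (2S)-5-(benzyloxy)-2-{4-(benzyloxy)-3-[(triisopropylsilyl)oxy]phenyl}-7-[(triisopropylsilyl)oxy]-2H-chromene | C1=Cc2c(OCc3ccccc3)cc(O[Si](C(C)C)(C(C)C)C(C)C)cc2O[C@@H]1c1ccc(OCc2ccccc2)c(O[Si](C(C)C)(C(C)C)C(C)C)c1
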